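The route rests on cutting the cyclobutane at C5–C11 and C4–C10. It uses the fact that the cyclobutane C4–C5–C11–C10 and its C3–C2–C1 bridge (the bicyclo[3.1.1]heptane) are strung on one geranyl-type chain C5–C4–C3–C2–C1–C11–C10–C9, so that a vinylketene (C5=C4, methylene on C3) can add across the C10=C11 alkene of the same chain. One thermal step should close the cyclobutanone and the six-membered ring and set C4, C10 and C11, the C9 silyl ether choosing the alkene face. The precursor is an (R)-8-silyloxy-3,7-dimethyldeca-2,6,9-trienoyl chloride; afterwards the seven-membered ring is closed onto the C5 ketone and the retained C9 oxygen steers C7.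

Key step: step 8

Assumption: atom labels C1–C11 are those of the target and are carried through all intermediates (the carbinol carbon C9 is C8 in the decatriene names; "tricycle" means the ring system of the target), and the face selection in step 8 is taken to follow the model given there.

Step 1
Reactants: 1 geranyl acetate
Product: 3 (2E,6E)-3,7-dimethyl-8-oxoocta-2,6-dien-1-yl acetate, via allylic alcohol 2 (not isolated)
Conditions: SeO2 (cat.), t-BuOOH, salicylic acid (cat.), CH2Cl2, rt; crude mixture then MnO2, CH2Cl2, rt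
Reagents that add atoms: selenium dioxide, O=[Se]=O (transfers the oxygen atom; kept in turnover by tert-butyl hydroperoxide, CC(C)(C)OO)
Why: SeO2 allylic oxidation (ene reaction, then [2,3]-sigmatropic shift) should take the (E)-methyl of the distal, more electron-rich trisubstituted alkene, and MnO2 converges the alcohol–aldehyde mixture on the enal.

Step 2
Reactants: 3 (2E,6E)-3,7-dimethyl-8-oxoocta-2,6-dien-1-yl acetate; 4 vinylmagnesium bromide
Product: 5 racemic (2E,6E)-8-hydroxy-3,7-dimethyldeca-2,6,9-trien-1-yl acetate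
Conditions: THF, −78 °C; aq NH4Cl
Reagents that add atoms: vinylmagnesium bromide 4, C=C[Mg]Br
Why: Grignard 1,2-addition to the aldehyde should be much faster at −78 °C than attack on the allylic acetate; the carbinol centre (C9) forms racemic.

Step 3
Reactants: 5 racemic (2E,6E)-8-hydroxy-3,7-dimethyldeca-2,6,9-trien-1-yl acetate
Product: 6 (2E,6E,8R)-8-hydroxy-3,7-dimethyldeca-2,6,9-trien-1-yl acetate
Conditions: Ti(OiPr)4 (cat.), L-(+)-diisopropyl tartrate (cat.), t-BuOOH (0.6 equiv), 4 Å molecular sieves, CH2Cl2, −20 °C, stopped near 55% conversion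
Reagents that add atoms: none
Why: Sharpless kinetic resolution: with L-(+)-tartrate the 8S enantiomer should be epoxidised fast at the trisubstituted alkene next to the carbinol, leaving the 8R alcohol (C9 of the target), while the vinyl group reacts far more slowly and the acetate-bearing alkene is not an allylic alcohol.

Step 4
Reactants: 6 (2E,6E,8R)-8-hydroxy-3,7-dimethyldeca-2,6,9-trien-1-yl acetate
Product: 7 (2E,6E,8R)-8-(tert-butyldimethylsilyloxy)-3,7-dimethyldeca-2,6,9-trien-1-yl acetate
Conditions: TBSCl, imidazole, DMF, rt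
Reagents that add atoms: tert-butyldimethylsilyl chloride, CC(C)(C)[Si](C)(C)Cl
Why: Standard silylation of a secondary alcohol; the silyl ether is electron-releasing enough to keep the C10=C11 alkene nucleophilic and is stable to all steps up to step 15.

Step 5
Reactants: 7 (2E,6E,8R)-8-(tert-butyldimethylsilyloxy)-3,7-dimethyldeca-2,6,9-trien-1-yl acetate
Product: 8 (2E,6E,8R)-8-(tert-butyldimethylsilyloxy)-3,7-dimethyldeca-2,6,9-trien-1-ol
Conditions: K2CO3, MeOH, 0 °C
Reagents that add atoms: none
Why: Transesterification removes the primary acetate while the secondary silyl ether is inert to carbonate in methanol.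

Step 6
Reactants: 8 (2E,6E,8R)-8-(tert-butyldimethylsilyloxy)-3,7-dimethyldeca-2,6,9-trien-1-ol
Product: 9 (2E,6E,8R)-8-(tert-butyldimethylsilyloxy)-3,7-dimethyldeca-2,6,9-trienal
Conditions: MnO2, CH2Cl2, rt
Reagents that add atoms: none
Why: MnO2 oxidises only the primary allylic alcohol and should keep the 2E geometry.

Step 7
Reactants: 9 (2E,6E,8R)-8-(tert-butyldimethylsilyloxy)-3,7-dimethyldeca-2,6,9-trienal
Product: 10 (2E,6E,8R)-8-(tert-butyldimethylsilyloxy)-3,7-dimethyldeca-2,6,9-trienoic acid
Conditions: NaClO2, NaH2PO4, 2-methyl-2-butene, t-BuOH/H2O, 0 °C to rt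
Reagents that add atoms: sodium chlorite, [Na+].[O-]Cl=O
Why: Pinnick oxidation converts the enal into the acid without touching alkenes or the silyl ether, the scavenger removing hypochlorous acid.

Step 8
Reactants: 10 (2E,6E,8R)-8-(tert-butyldimethylsilyloxy)-3,7-dimethyldeca-2,6,9-trienoic acid
Product: 13 (1R,5S,7S)-7-[(1R)-1-(tert-butyldimethylsilyloxy)prop-2-en-1-yl]-7-methyl-2-methylidenebicyclo[3.1.1]heptan-6-one (C10 methyl syn to the C1–C3 bridge; C9 arm anti), via acid chloride 11 (not isolated), via vinylketene 12 (not isolated)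
Conditions: 1-chloro-N,N,2-trimethylprop-1-en-1-amine, CH2Cl2, 0 °C to rt; crude 11 added slowly to Et3N, toluene, reflux, high dilution
Reagents that add atoms: none
Why: Et3N removes a proton from the C3 methyl of acid chloride 11 (vinylogous dehydrochlorination) to give vinylketene 12, whose electrophilic C5 bonds to the less substituted alkene carbon C11 while positive charge builds at tertiary C10, which closes onto C4 in a concerted, asynchronous [2+2] cycloaddition. The closest known reaction type is the intramolecular vinylketene–alkene cycloaddition of geranoyl-type chlorides (bridged, type 2 mode) that gives 2-methylidenebicyclo[3.1.1]heptan-6-ones. The six-membered ring C11–C1–C2–C3–C4–C5 closes by the C5–C11 bond, the three-atom tether C1–C3 allowing only the bridged mode, and the cyclobutanone closes by the C4–C10 bond in the same event. C4 and C11 are set together by the tether (cis bridgeheads), and C10 by the E alkene, because suprafacial addition keeps its methyl cis to C1 and therefore syn to the C1–C3 bridge, with C9 anti. The step needs face selectivity at C10=C11, which the (R)-C9 centre should supply as in hydroboration of 2-methyl allylic ethers: C9–H eclipses the alkene, the C–O bond lies near the alkene plane beside the C10 methyl where it does not drain the developing cation, and C4 arrives anti to the vinyl group, which gives the ring configuration drawn for 13. Bridged rather than fused regiochemistry follows from cation stability at C10, and the monosubstituted vinyl group is too electron-poor and too remote to compete.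

Step 9
Reactants: 13 (1R,5S,7S)-7-[(1R)-1-(tert-butyldimethylsilyloxy)prop-2-en-1-yl]-7-methyl-2-methylidenebicyclo[3.1.1]heptan-6-one
Product: 14 (3R)-3-(tert-butyldimethylsilyloxy)-3-[(1R,5S,7S)-7-methyl-2-methylidene-6-oxobicyclo[3.1.1]heptan-7-yl]propanal
Conditions: PdCl2(PhCN)2 (cat.), CuCl2·2H2O (cat.), AgNO2 (cat.), t-BuOH/MeNO2, O2 (1 atm), rt
Reagents that add atoms: dioxygen, O=O
Why: Nitrite-modified, aldehyde-selective Wacker oxidation should place oxygen on the terminal carbon (C7) of the monosubstituted alkene, a preference reinforced by the allylic silyl ether and the neighbouring quaternary carbon, while the 1,1-disubstituted C3 methylidene is a poor Wacker substrate.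

Step 10
Reactants: 14 (3R)-3-(tert-butyldimethylsilyloxy)-3-[(1R,5S,7S)-7-methyl-2-methylidene-6-oxobicyclo[3.1.1]heptan-7-yl]propanal; 15 2-bromopropene
Product: 16 (5R)-5-(tert-butyldimethylsilyloxy)-2-methyl-5-[(1R,5S,7S)-7-methyl-2-methylidene-6-oxobicyclo[3.1.1]heptan-7-yl]pent-1-en-3-ol (both C3 epimers)
Conditions: CrCl2 (4 equiv), NiCl2 (cat.), DMF, rt
Reagents that add atoms: 2-bromopropene 15, CC(Br)=C
Why: Nozaki–Hiyama–Kishi coupling: the alkenylchromium reagent adds to aldehydes only, so the hindered, non-enolisable cyclobutanone is left alone; the new carbinol (C7) forms as an epimer mixture that step 11 erases.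

Step 11
Reactants: 16 (5R)-5-(tert-butyldimethylsilyloxy)-2-methyl-5-[(1R,5S,7S)-7-methyl-2-methylidene-6-oxobicyclo[3.1.1]heptan-7-yl]pent-1-en-3-ol
Product: 17 (5R)-5-(tert-butyldimethylsilyloxy)-2-methyl-5-[(1R,5S,7S)-7-methyl-2-methylidene-6-oxobicyclo[3.1.1]heptan-7-yl]pent-1-en-3-one
Conditions: Dess–Martin periodinane, NaHCO3, CH2Cl2, 0 °C to rt
Reagents that add atoms: none
Why: Dess–Martin oxidation under buffered, neutral conditions should give the isopropenyl ketone without β-elimination of the silyloxy group.

Step 12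
Reactants: 17 (5R)-5-(tert-butyldimethylsilyloxy)-2-methyl-5-[(1R,5S,7S)-7-methyl-2-methylidene-6-oxobicyclo[3.1.1]heptan-7-yl]pent-1-en-3-one
Product: 18 tricyclic aldol: 5-hydroxy-9-(tert-butyldimethylsilyloxy)-3-methylidene tricycle with C7 ketone and C6 gem-dimethyl (C5–OH syn to the C1–C3 bridge; C6 anti; 9R)
Conditions: [(Ph3P)CuH]6 (1.2 equiv of hydride), toluene, −40 °C to 0 °C; aq NH4Cl
Reagents that add atoms: none
Why: Copper hydride conjugate reduction–aldol cyclisation (reductive aldol): hydride adds to the unsubstituted β-carbon to give the C6 copper enolate regiospecifically, which should add to the strained C5 carbonyl, and because the chain hangs from the anti position of C10 the enolate can only reach the C5 face anti to the C1–C3 bridge, so the seven-membered ring closes with C6 anti and C5–OH syn.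

Step 13
Reactants: 18 tricyclic aldol
Product: 19 C5 methyl oxalate of 18
Conditions: ClC(O)CO2Me, pyridine, DMAP (cat.), CH2Cl2, 0 °C to rt
Reagents that add atoms: methyl chlorooxoacetate, COC(=O)C(Cl)=O
Why: Acylation with a small, very electrophilic acid chloride under amine conditions should esterify the outward-pointing tertiary hydroxyl without the alkoxide formation that would invite retro-aldol cleavage.

Step 14
Reactants: 19 C5 methyl oxalate of 18
Product: 20 9-(tert-butyldimethylsilyloxy)-3-methylidene tricyclic C7 ketone with C5–H (C5–H syn to the C1–C3 bridge; C6 anti; 9R)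
Conditions: Bu3SnH, AIBN (cat.), toluene, reflux
Reagents that add atoms: none
Why: Barton–McCombie-type radical deoxygenation of a tertiary methyl oxalate: the C5 bridgehead radical can accept hydrogen only on its open side, so C5–H should form syn to the C1–C3 bridge with C6 anti, as in the target.

Step 15
Reactants: 20 9-(tert-butyldimethylsilyloxy)-3-methylidene tricyclic C7 ketone
Product: 21 9-hydroxy-3-methylidene tricyclic C7 ketone (β-hydroxy ketone; 9R)
Conditions: HF·pyridine, pyridine, THF, 0 °C to rt
Reagents that add atoms: none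
Why: Buffered fluoride desilylation should free the C9 hydroxyl without the basic conditions that could cause retro-aldol cleavage or β-elimination.

Step 16
Reactants: 21 9-hydroxy-3-methylidene tricyclic C7 ketone; 22 tiglic aldehyde, (E)-2-methylbut-2-enal
Product: 23 9-O-tigloyl-7-hydroxy-3-methylidene tricycle (7,9-anti)
Conditions: SmI2 (0.3 equiv), tiglic aldehyde (excess), THF, −10 °C
Reagents that add atoms: tiglic aldehyde 22, C/C=C(\C)C=O
Why: Evans–Tishchenko reduction: the C9 samarium hemiacetal of the aldehyde transfers hydride within a six-membered transition state to the C7 ketone on the face of the C9 oxygen, which should give the 7,9-anti diol with the tiglate already on O9 and O7 free.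

Step 17
Reactants: 23 9-O-tigloyl-7-hydroxy-3-methylidene tricycle; 24 senecioyl chloride, 3-methylbut-2-enoyl chloride
Product: 25 7-O-senecioyl-9-O-tigloyl-3-methylidene tricycle
Conditions: pyridine, DMAP (cat.), CH2Cl2, 0 °C to 40 °C
Reagents that add atoms: senecioyl chloride 24, CC(C)=CC(Cl)=O
Why: DMAP-catalysed acylation of the hindered C7 alcohol; pyridine in place of a trialkylamine limits vinylketene formation and hence deconjugation of the senecioyl group, and acyl migration is blocked by the trans relation of O7 and O9.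

Step 18
Reactants: 25 7-O-senecioyl-9-O-tigloyl-3-methylidene tricycle
Product: 26 7-O-senecioyl-9-O-tigloyl tricycle with C2=C3 alkene and C3 methyl
Conditions: RhCl3·3H2O (cat.), EtOH/CHCl3, 70 °C
Reagents that add atoms: none
Why: Rhodium hydride alkene isomerisation should move the exocyclic double bond into the ring (the thermodynamic direction, as for β-pinene to α-pinene), and only C2 can take it because C4 is a bridgehead.

Step 19
Reactants: 26 7-O-senecioyl-9-O-tigloyl tricycle with C2=C3 alkene
Product: 27 CNP0277258.1 (target)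
Conditions: CrO3, 3,5-dimethylpyrazole, CH2Cl2, −20 °C
Reagents that add atoms: chromium trioxide, O=[Cr](=O)=O
Why: Allylic oxidation with the hexavalent chromium–dimethylpyrazole complex should convert the ring allylic methylene C1 into the conjugated ketone (verbenone-type enone), the bridgehead C4–H and the electron-poor enoate methyls being much less reactive.

Compound list
1 | geranyl acetate, (2E)-3,7-dimethylocta-2,6-dien-1-yl acetate | CC(C)=CCC/C(C)=C/COC(C)=O | starting material
2 | (2E,6E)-8-hydroxy-3,7-dimethylocta-2,6-dien-1-yl acetate | OC/C(C)=C/CC/C(C)=C/COC(C)=O | intermediate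
3 | (2E,6E)-3,7-dimethyl-8-oxoocta-2,6-dien-1-yl acetate | O=C/C(C)=C/CC/C(C)=C/COC(C)=O | intermediate
4 | vinylmagnesium bromide | C=C[Mg]Br | starting material
5 | racemic (2E,6E)-8-hydroxy-3,7-dimethyldeca-2,6,9-trien-1-yl acetate | C=CC(O)/C(C)=C/CC/C(C)=C/COC(C)=O | intermediate
6 | (2E,6E,8R)-8-hydroxy-3,7-dimethyldeca-2,6,9-trien-1-yl acetate | C=C[C@@H](O)/C(C)=C/CC/C(C)=C/COC(C)=O | intermediate
7 | (2E,6E,8R)-8-(tert-butyldimethylsilyloxy)-3,7-dimethyldeca-2,6,9-trien-1-yl acetate | C=C[C@@H](O[Si](C)(C)C(C)(C)C)/C(C)=C/CC/C(C)=C/COC(C)=O | intermediate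
8 | (2E,6E,8R)-8-(tert-butyldimethylsilyloxy)-3,7-dimethyldeca-2,6,9-trien-1-ol | C=C[C@@H](O[Si](C)(C)C(C)(C)C)/C(C)=C/CC/C(C)=C/CO | intermediate
9 | (2E,6E,8R)-8-(tert-butyldimethylsilyloxy)-3,7-dimethyldeca-2,6,9-trienal | C=C[C@@H](O[Si](C)(C)C(C)(C)C)/C(C)=C/CC/C(C)=C/C=O | intermediate
10 | (2E,6E,8R)-8-(tert-butyldimethylsilyloxy)-3,7-dimethyldeca-2,6,9-trienoic acid | C=C[C@@H](O[Si](C)(C)C(C)(C)C)/C(C)=C/CC/C(C)=C/C(=O)O | intermediate
11 | (2E,6E,8R)-8-(tert-butyldimethylsilyloxy)-3,7-dimethyldeca-2,6,9-trienoyl chloride (key-step precursor) | ClC(=O)/C=C(\C)CC/C=C(\C)[C@H](O[Si](C)(C)C(C)(C)C)C=C | intermediate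
12 | vinylketene, (6E,8R)-8-(tert-butyldimethylsilyloxy)-7-methyl-3-methylidenedeca-1,6,9-trien-1-one | O=C=CC(=C)CC/C=C(\C)[C@H](O[Si](C)(C)C(C)(C)C)C=C | intermediate
13 | (1R,5S,7S)-7-[(1R)-1-(tert-butyldimethylsilyloxy)prop-2-en-1-yl]-7-methyl-2-methylidenebicyclo[3.1.1]heptan-6-one; C10 methyl syn to the C1–C3 bridge, C9 arm anti | C=C[C@@H](O[Si](C)(C)C(C)(C)C)[C@@]1(C)[C@@H]2CCC(=C)[C@H]1C2=O | intermediate
14 | (3R)-3-(tert-butyldimethylsilyloxy)-3-[(1R,5S,7S)-7-methyl-2-methylidene-6-oxobicyclo[3.1.1]heptan-7-yl]propanal | O=CC[C@@H](O[Si](C)(C)C(C)(C)C)[C@@]1(C)[C@@H]2CCC(=C)[C@H]1C2=O | intermediate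
15 | 2-bromopropene | CC(Br)=C | starting material
16 | (5R)-5-(tert-butyldimethylsilyloxy)-2-methyl-5-[(1R,5S,7S)-7-methyl-2-methylidene-6-oxobicyclo[3.1.1]heptan-7-yl]pent-1-en-3-ol, both C3 epimers | C=C(C)C(O)C[C@@H](O[Si](C)(C)C(C)(C)C)[C@@]1(C)[C@@H]2CCC(=C)[C@H]1C2=O | intermediate
17 | (5R)-5-(tert-butyldimethylsilyloxy)-2-methyl-5-[(1R,5S,7S)-7-methyl-2-methylidene-6-oxobicyclo[3.1.1]heptan-7-yl]pent-1-en-3-one | C=C(C)C(=O)C[C@@H](O[Si](C)(C)C(C)(C)C)[C@@]1(C)[C@@H]2CCC(=C)[C@H]1C2=O | intermediate
18 | tricyclic aldol: 5-hydroxy-9-(tert-butyldimethylsilyloxy)-3-methylidene tricycle, C7 ketone, C6 gem-dimethyl; C5–OH syn to the C1–C3 bridge, C6 anti, 9R | CC(C)(C)[Si](C)(C)O[C@@H]1CC(=O)C(C)(C)[C@]2(O)[C@H]3CCC(=C)[C@@H]2[C@]31C | intermediate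
19 | C5 methyl oxalate of 18 | CC(C)(C)[Si](C)(C)O[C@@H]1CC(=O)C(C)(C)[C@]2(OC(=O)C(=O)OC)[C@H]3CCC(=C)[C@@H]2[C@]31C | intermediate
20 | 9-(tert-butyldimethylsilyloxy)-3-methylidene tricyclic C7 ketone; C5–H syn to the C1–C3 bridge, C6 anti, 9R | CC(C)(C)[Si](C)(C)O[C@@H]1CC(=O)C(C)(C)[C@@H]2[C@H]3CCC(=C)[C@@H]2[C@]31C | intermediate
21 | 9-hydroxy-3-methylidene tricyclic C7 ketone, 9R | O[C@@H]1CC(=O)C(C)(C)[C@@H]2[C@H]3CCC(=C)[C@@H]2[C@]31C | intermediate
22 | tiglic aldehyde, (E)-2-methylbut-2-enal | C/C=C(\C)C=O | starting material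
23 | 9-O-tigloyl-7-hydroxy-3-methylidene tricycle; O7 and O9 trans (7,9-anti) | C/C=C(\C)C(=O)O[C@@H]1C[C@@H](O)C(C)(C)[C@@H]2[C@H]3CCC(=C)[C@@H]2[C@]31C | intermediate
24 | senecioyl chloride, 3-methylbut-2-enoyl chloride | CC(C)=CC(Cl)=O | starting material
25 | 7-O-senecioyl-9-O-tigloyl-3-methylidene tricycle | C/C=C(\C)C(=O)O[C@@H]1C[C@@H](OC(=O)C=C(C)C)C(C)(C)[C@@H]2[C@H]3CCC(=C)[C@@H]2[C@]31C | intermediate
26 | 7-O-senecioyl-9-O-tigloyl tricycle with C2=C3 alkene and C3 methyl | C/C=C(\C)C(=O)O[C@@H]1C[C@@H](OC(=O)C=C(C)C)C(C)(C)[C@@H]2[C@H]3CC=C(C)[C@@H]2[C@]31C | intermediate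
27 | CNP0277258.1: C1 ketone, C2=C3 enone, C7 senecioate, C9 tiglate | C/C=C(\C)C(=O)O[C@@H]1C[C@@H](OC(=O)C=C(C)C)C(C)(C)[C@@H]2[C@H]3C(=O)C=C(C)[C@@H]2[C@]31C | target

Total step count: 19. Longest linear sequence: 19 steps (1 to 27); the other starting materials 4, 15, 22 and 24 enter directly.

Steps most likely to fail

Step 8. The C9 ether may discriminate the two faces of C10=C11 only weakly at 110 °C, and slow γ-deprotonation may let the ketene oligomerise. The fallback sets out from acid 10 and changes the way the ketene is made. Deconjugative α-protonation of the dienolate (LDA, 2.2 equiv, THF, −78 °C, then AcOH) should give (6E,8R)-8-(tert-butyldimethylsilyloxy)-7-methyl-3-methylidenedeca-6,9-dienoic acid F1. 1-Chloro-N,N,2-trimethylprop-1-en-1-amine then gives (6E,8R)-8-(tert-butyldimethylsilyloxy)-7-methyl-3-methylidenedeca-6,9-dienoyl chloride F2. Its acidic C4 methylene lets Et3N form the same vinylketene 12 at or below room temperature, so the ring closure can be run at 25–60 °C, where the bias from C9 weighs more. The route is rejoined at 13.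

Step 12. The copper enolate may be quenched before it reaches the hindered C5 carbonyl (plain conjugate reduction), or the strained aldolate may revert. The fallback sets out from enone 17 and uses a regiodefined samarium enolate. RhCl(PPh3)3-catalysed 1,4-hydrosilylation with Et3SiH should give the triethylsilyl enol ether F3. NBS (THF, −78 °C) converts it into the tertiary α-bromo ketone F4. SmI2 (THF, −78 °C) then closes the ring by an intramolecular Reformatsky reaction through an irreversible trivalent samarium aldolate. The route is rejoined at 18.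

Step 9. Oxygen may be delivered to the internal carbon (methyl ketone), or divalent palladium may engage the exocyclic C3 methylidene (migration or π-allyl formation). The fallback sets out from 13 and replaces the oxidation by a metathesis–oxidation pair. Cross-metathesis with vinylboronic acid pinacol ester (second-generation Hoveyda–Grubbs catalyst, CH2Cl2, 40 °C) should give the (E)-alkenylboronic acid pinacol ester F5. Anhydrous trimethylamine N-oxide (THF, reflux) oxidises the C–B bond without Baeyer–Villiger risk for the cyclobutanone and gives the aldehyde after tautomerisation. The route is rejoined at 14.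

Further compounds
F1 | step 8 | (6E,8R)-8-(tert-butyldimethylsilyloxy)-7-methyl-3-methylidenedeca-6,9-dienoic acid | C=C[C@@H](O[Si](C)(C)C(C)(C)C)/C(C)=C/CCC(=C)CC(=O)O
F2 | step 8 | (6E,8R)-8-(tert-butyldimethylsilyloxy)-7-methyl-3-methylidenedeca-6,9-dienoyl chloride | C=C[C@@H](O[Si](C)(C)C(C)(C)C)/C(C)=C/CCC(=C)CC(Cl)=O
F3 | step 12 | triethylsilyl enol ether of the isopropyl ketone derived from 17 (C6=C7 enol ether) | CC(C)=C(O[Si](CC)(CC)CC)C[C@@H](O[Si](C)(C)C(C)(C)C)[C@@]1(C)[C@@H]2CCC(=C)[C@H]1C2=O
F4 | step 12 | α-bromo ketone: 2-bromo-2-methyl analogue of the saturated ketone derived from 17 | CC(C)(Br)C(=O)C[C@@H](O[Si](C)(C)C(C)(C)C)[C@@]1(C)[C@@H]2CCC(=C)[C@H]1C2=O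
F5 | step 9 | (E)-alkenylboronic acid pinacol ester from 13 (boron on C7) | CC1(C)OB(/C=C/[C@@H](O[Si](C)(C)C(C)(C)C)[C@@]2(C)[C@@H]3CCC(=C)[C@H]2C3=O)OC1(C)C
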